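**Retrosynthetic overview**

- The target is cut last at C5: a Suzuki–Miyaura coupling of the 5-chloro-dihydrobenzofuran with (E)-propenylboronic acid, so the propenyl group never meets the acid or the earlier palladium step.
- The only ring that is made is the dihydrofuran ring. It closes late at O1–C2: C–B is oxidised to C–OH, then acid removes the MOM group and the phenol traps the C2 benzylic cation trans to the C3 methyl.
- The strategy rests on C2–C3–CH3 (benzofuran numbering) being a propenyl unit, with the trimethoxyphenyl ring and O1 on C2 and ring A carbon C3a on C3. C2–C1′ and C3–C3a are both made in one conjunctive coupling across the C=C of an (E)-propenylboron ate complex, and the boron marks where O1 goes.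
- Fragments: the ring A triflate from 2-hydroxy-4-methoxybenzaldehyde (chlorination, MOM ether, Baeyer–Villiger, triflation); the propenylboronic ester of the cis-diol from acenaphthoquinone; trimethoxyphenyllithium from the bromide.

Key step: step 7

Remark on numbering: C2, C3, C3a, C5 and O1 refer to the benzofuran numbering of the target; C1′ is the attached carbon of the trimethoxyphenyl ring.

Assumption: the (Sp,Sp) enantiomer of the ferrocenyl bisphosphine is taken to give the (1R,2S) boronate; if the sense of induction is the opposite, the (Rp,Rp) ligand is used and nothing else changes.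

**Route**

Step 1
Reactants: 1 2-hydroxy-4-methoxybenzaldehyde
Product: 2 5-chloro-2-hydroxy-4-methoxybenzaldehyde
Conditions: NCS (1.05 equiv), TsOH·H2O (cat.), MeCN, rt to 50 °C
Reagents that add atoms: N-chlorosuccinimide, O=C1CCC(=O)N1Cl
Why: Electrophilic aromatic chlorination should go to C5, which is para to the hydroxyl, ortho to the methoxy group and meta to the aldehyde, while C3 is flanked by two substituents.

Step 2
Reactants: 2 5-chloro-2-hydroxy-4-methoxybenzaldehyde
Product: 3 5-chloro-4-methoxy-2-(methoxymethoxy)benzaldehyde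
Conditions: MOMCl, K2CO3, DMF, 0 °C to rt
Reagents that add atoms: chloromethyl methyl ether, COCCl
Why: O-Alkylation of the phenoxide (Williamson-type MOM ether formation) masks the oxygen that later becomes O1 with a group that survives base, organometallics and peroxide.

Step 3
Reactants: 3 5-chloro-4-methoxy-2-(methoxymethoxy)benzaldehyde
Product: 5 5-chloro-4-methoxy-2-(methoxymethoxy)phenol, via aryl formate 4 (not isolated)
Conditions: mCPBA (1.2 equiv), CH2Cl2, 0 °C to rt; then MeOH, Et3N (cat.), rt
Reagents that add atoms: meta-chloroperoxybenzoic acid, OOC(=O)c1cccc(Cl)c1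
Why: In this Baeyer–Villiger (Dakin-type) oxidation the electron-rich aryl group, with oxygen ortho and para to the formyl carbon, should migrate in preference to hydrogen, and the labile aryl formate is cleaved by base-catalysed methanolysis.

Step 4
Reactants: 5 5-chloro-4-methoxy-2-(methoxymethoxy)phenol
Product: 6 5-chloro-4-methoxy-2-(methoxymethoxy)phenyl trifluoromethanesulfonate
Conditions: Tf2O, pyridine, CH2Cl2, −10 to 0 °C
Reagents that add atoms: trifluoromethanesulfonic anhydride, O=S(=O)(OS(=O)(=O)C(F)(F)F)C(F)(F)F
Why: O-Sulfonylation of the phenol under pyridine buffering gives the aryl triflate without touching the acid-labile MOM ether.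

Step 5
Reactants: 7 acenaphthoquinone
Product: 8 cis-1,2-dimethyl-1,2-dihydroacenaphthylene-1,2-diol (meso)
Conditions: AlMe3 (4 equiv), toluene, 0 °C to rt; aqueous Rochelle salt/HCl work-up; recrystallisation
Reagents that add atoms: trimethylaluminium, C[Al](C)C
Why: Double 1,2-addition of methylaluminium to the diketone should give the cis diol, because the second methyl group enters anti to the bulky aluminium alkoxide formed first; crystallisation removes any trans isomer.

Step 6
Reactants: 9 (E)-prop-1-enylboronic acid; 8 cis-1,2-dimethyl-1,2-dihydroacenaphthylene-1,2-diol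
Product: 10 (E)-prop-1-enylboronic ester of diol 8
Conditions: 4 Å MS, CH2Cl2, rt
Reagents that add atoms: none
Why: Condensation of a boronic acid with a cis-1,2-diol to the five-membered cyclic boronic ester is driven by removal of water and leaves the (E) alkene untouched.

Step 7
Reactants: 11 5-bromo-1,2,3-trimethoxybenzene; 10 (E)-prop-1-enylboronic ester of diol 8; 6 5-chloro-4-methoxy-2-(methoxymethoxy)phenyl trifluoromethanesulfonate
Product: 14 (1R,2S)-2-[5-chloro-4-methoxy-2-(methoxymethoxy)phenyl]-1-(3,4,5-trimethoxyphenyl)propylboronic ester of diol 8, via 3,4,5-trimethoxyphenyllithium 12 (not isolated), via lithium ate complex 13 (not isolated)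
Conditions: 11, t-BuLi (2.0 equiv), THF, −78 °C; then 10, −78 °C to rt; solvent removed; then 6, Pd(OAc)2 (3 mol %), (Sp,Sp)-2,2′-bis[(R)-(dimethylamino)(phenyl)methyl]-1,1′-bis[bis(3,5-dimethylphenyl)phosphino]ferrocene (3.6 mol %), KOTf (1 equiv), THF, 60 °C
Reagents that add atoms: tert-butyllithium, CC(C)(C)[Li] (supplies the lithium of 12 and 13; none of its atoms remain in 14)
Why: This is a palladium-catalysed enantioselective conjunctive cross-coupling, a reaction type established for β-substituted (E)-alkenylboron ate complexes carrying this hindered diol, with aryl migrating groups and aryl triflates. Zerovalent palladium inserts into the C–OTf bond of 6; the resulting cationic arylpalladium (divalent palladium) binds the C2=C3 π bond of 13, the trimethoxyphenyl group shifts from boron to C2 anti to palladium while C3 becomes bound to the metal, and reductive elimination joins ring A to C3. No ring is closed. The chiral ferrocenyl bisphosphine chooses the alkene face and so fixes C3, and the anti 1,2-shift followed by retentive reductive elimination turns the (E) geometry into the (1R,2S) relationship between C2 and C3. The step needs conjunctive coupling to win over direct transfer of the propenyl group to palladium, which the bulky acenaphthene-derived diol on boron secures, and it needs the C–OTf bond to react in preference to the C–Cl bond, which the inertness of an electron-rich aryl chloride toward a diarylphosphine–palladium catalyst at 60 °C secures. KOTf is added to take up the bromide left by the lithium–bromine exchange, which would otherwise block the cationic palladium site; boron in 13 is a pseudo-asymmetric centre, but both epimers give the same 14.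

Step 8
Reactants: 14 (1R,2S)-2-[5-chloro-4-methoxy-2-(methoxymethoxy)phenyl]-1-(3,4,5-trimethoxyphenyl)propylboronic ester of diol 8
Product: 15 (1R,2R)-2-[5-chloro-4-methoxy-2-(methoxymethoxy)phenyl]-1-(3,4,5-trimethoxyphenyl)propan-1-ol
Conditions: NaOH (3 M aq), H2O2 (30 % aq), THF, 0 °C to rt
Reagents that add atoms: hydrogen peroxide, OO
Why: Boronate oxidation proceeds by 1,2-migration of carbon from boron to oxygen with retention, so the oxygen takes the place of boron at C2 (the descriptor at C3 changes from S to R only because the priorities change); the diol 8 is recovered.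

Step 9
Reactants: 15 (1R,2R)-2-[5-chloro-4-methoxy-2-(methoxymethoxy)phenyl]-1-(3,4,5-trimethoxyphenyl)propan-1-ol
Product: 17 (2R,3R)-5-chloro-6-methoxy-3-methyl-2-(3,4,5-trimethoxyphenyl)-2,3-dihydro-1-benzofuran, via phenol diol 16 (not isolated)
Conditions: HCl (conc., 5 equiv), MeOH, 45 °C
Reagents that add atoms: none
Why: Acid-catalysed acetal cleavage frees the phenol, and ionisation of the benzylic alcohol gives the trimethoxybenzyl cation, which the phenol traps in an SN1 cycloetherification; C2 is set trans to the C3 methyl by substrate control (the less strained closure, with any cis isomer re-ionising to trans), while C3 is not involved.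

Step 10
Reactants: 17 (2R,3R)-5-chloro-6-methoxy-3-methyl-2-(3,4,5-trimethoxyphenyl)-2,3-dihydro-1-benzofuran; 9 (E)-prop-1-enylboronic acid
Product: 18 (2R,3R)-6-methoxy-3-methyl-5-[(E)-prop-1-enyl]-2-(3,4,5-trimethoxyphenyl)-2,3-dihydro-1-benzofuran
Conditions: Pd(OAc)2 (3 mol %), SPhos (6 mol %), K3PO4, toluene/H2O (10:1), 90 °C
Reagents that add atoms: none
Why: Suzuki–Miyaura coupling with a dialkylbiarylphosphine ligand activates the electron-rich aryl chloride and transfers the alkenyl group with retention of the (E) geometry; the base does not touch the two benzylic stereocentres.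

**Compound list**

1 | 2-hydroxy-4-methoxybenzaldehyde | O=Cc1ccc(OC)cc1O | starting material
2 | 5-chloro-2-hydroxy-4-methoxybenzaldehyde | O=Cc1cc(Cl)c(OC)cc1O | intermediate
3 | 5-chloro-4-methoxy-2-(methoxymethoxy)benzaldehyde | O=Cc1cc(Cl)c(OC)cc1OCOC | intermediate
4 | 5-chloro-4-methoxy-2-(methoxymethoxy)phenyl formate | O=COc1cc(Cl)c(OC)cc1OCOC | intermediate
5 | 5-chloro-4-methoxy-2-(methoxymethoxy)phenol | Oc1cc(Cl)c(OC)cc1OCOC | intermediate
6 | 5-chloro-4-methoxy-2-(methoxymethoxy)phenyl trifluoromethanesulfonate | COCOc1cc(OC)c(Cl)cc1OS(=O)(=O)C(F)(F)F | intermediate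
7 | acenaphthoquinone | O=C1C(=O)c2cccc3cccc1c23 | starting material
8 | cis-1,2-dimethyl-1,2-dihydroacenaphthylene-1,2-diol (meso) | C[C@]1(O)[C@@](C)(O)c2cccc3cccc1c23 | intermediate
9 | (E)-prop-1-enylboronic acid | C/C=C/B(O)O | starting material
10 | (E)-prop-1-enylboronic ester of diol 8 | C[C@]12OB(/C=C/C)O[C@@]1(C)c1cccc3cccc2c13 | intermediate
11 | 5-bromo-1,2,3-trimethoxybenzene | COc1cc(Br)cc(OC)c1OC | starting material
12 | 3,4,5-trimethoxyphenyllithium | [Li]c1cc(OC)c(OC)c(OC)c1 | intermediate
13 | lithium [(E)-prop-1-enyl](3,4,5-trimethoxyphenyl)borate of diol 8 (ate complex, configuration at boron not defined) | C[C@]12O[B-](/C=C/C)(c4cc(OC)c(OC)c(OC)c4)O[C@@]1(C)c1cccc3cccc2c13.[Li+] | intermediate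
14 | (1R,2S)-2-[5-chloro-4-methoxy-2-(methoxymethoxy)phenyl]-1-(3,4,5-trimethoxyphenyl)propylboronic ester of diol 8 | C[C@]12OB([C@@H](c5cc(OC)c(OC)c(OC)c5)[C@@H](c6cc(Cl)c(OC)cc6OCOC)C)O[C@@]1(C)c1cccc3cccc2c13 | intermediate
15 | (1R,2R)-2-[5-chloro-4-methoxy-2-(methoxymethoxy)phenyl]-1-(3,4,5-trimethoxyphenyl)propan-1-ol | O[C@@H](c1cc(OC)c(OC)c(OC)c1)[C@@H](c1cc(Cl)c(OC)cc1OCOC)C | intermediate
16 | 4-chloro-2-[(1R,2R)-1-hydroxy-1-(3,4,5-trimethoxyphenyl)propan-2-yl]-5-methoxyphenol | O[C@@H](c1cc(OC)c(OC)c(OC)c1)[C@@H](c1cc(Cl)c(OC)cc1O)C | intermediate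
17 | (2R,3R)-5-chloro-6-methoxy-3-methyl-2-(3,4,5-trimethoxyphenyl)-2,3-dihydro-1-benzofuran | Clc1cc2c(cc1OC)O[C@@H](c1cc(OC)c(OC)c(OC)c1)[C@@H]2C | intermediate
18 | (2R,3R)-6-methoxy-3-methyl-5-[(E)-prop-1-enyl]-2-(3,4,5-trimethoxyphenyl)-2,3-dihydro-1-benzofuran | C/C=C/c1cc2c(cc1OC)O[C@@H](c1cc(OC)c(OC)c(OC)c1)[C@@H]2C | target

**Step count and risks**

Total steps: 10. Longest linear sequence: 8 steps (steps 1, 2, 3, 4, 7, 8, 9, 10).

Steps most likely to fail:

1. Step 7. The propenyl group may transfer directly from boron to palladium (plain Suzuki coupling). Alkene binding may stall at a palladium centre crowded by the ortho methoxymethoxy group, or the facial selectivity may be too low. The fallback sets out from 12 (made from 11 as in step 7) and 6 and comes back at 15. Acylation of 12 with N-methoxy-N-methylpropanamide (THF, −78 °C) should give 1-(3,4,5-trimethoxyphenyl)propan-1-one F1. Palladium-catalysed α-arylation of F1 with triflate 6 (Pd2(dba)3, Xantphos, K3PO4, toluene, 80 °C) should give racemic 2-[5-chloro-4-methoxy-2-(methoxymethoxy)phenyl]-1-(3,4,5-trimethoxyphenyl)propan-1-one F2. Asymmetric hydrogenation of F2 with dynamic kinetic resolution (RuCl2[(S)-xylbinap][(S)-daipen] or its mirror image, t-BuOK, i-PrOH, H2), in which base racemises the doubly activated α-centre, should deliver 15. Should the C1 epimer form instead, it serves equally, because step 9 erases that centre.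

2. Step 9. The benzylic cation may lose the C3 proton to give an α-methylstilbene and be reprotonated (or suffer a 1,2-hydride shift), which erodes the C3 configuration; trans selectivity may also be incomplete. The fallback sets out from 15 and comes back at 17, and replaces the cation by two SN2 inversions. Mitsunobu esterification of 15 (4-nitrobenzoic acid, PPh3, DIAD, THF) should give the inverted (1S,2R)-2-[5-chloro-4-methoxy-2-(methoxymethoxy)phenyl]-1-(3,4,5-trimethoxyphenyl)propyl 4-nitrobenzoate F3. Methanolysis (K2CO3, MeOH) should give the (1S,2R) alcohol F4. Non-acidic MOM removal (TMSOTf, 2,2′-bipyridyl, CH2Cl2, 0 °C; then H2O) should give 4-chloro-2-[(1S,2R)-1-hydroxy-1-(3,4,5-trimethoxyphenyl)propan-2-yl]-5-methoxyphenol F5. Intramolecular Mitsunobu etherification of F5 (PPh3, DIAD, THF, 0 °C) inverts C1 a second time and should close the trans ring of 17.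

3. Step 10. Oxidative addition at the electron-rich, ortho-methoxylated chloride may be slow enough for the propenylboronic acid to protodeboronate, or the alkene geometry may erode. The fallback sets out from 17 and comes back at 18, and reverses the polarity of the coupling. Miyaura borylation of 17 (B2pin2, Pd2(dba)3, XPhos, KOAc, dioxane, 100 °C) should give (2R,3R)-6-methoxy-3-methyl-5-(4,4,5,5-tetramethyl-1,3,2-dioxaborolan-2-yl)-2-(3,4,5-trimethoxyphenyl)-2,3-dihydro-1-benzofuran F6. F6 is then coupled with (E)-1-bromoprop-1-ene (Pd(PPh3)4, K2CO3, DME/H2O, 80 °C), whose oxidative addition is fast and stereoretentive.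

**Further compounds**

F1 | step 7 | 1-(3,4,5-trimethoxyphenyl)propan-1-one | CCC(=O)c1cc(OC)c(OC)c(OC)c1
F2 | step 7 | racemic 2-[5-chloro-4-methoxy-2-(methoxymethoxy)phenyl]-1-(3,4,5-trimethoxyphenyl)propan-1-one | CC(C(=O)c1cc(OC)c(OC)c(OC)c1)c1cc(Cl)c(OC)cc1OCOC
F3 | step 9 | (1S,2R)-2-[5-chloro-4-methoxy-2-(methoxymethoxy)phenyl]-1-(3,4,5-trimethoxyphenyl)propyl 4-nitrobenzoate | O=C(O[C@H](c1cc(OC)c(OC)c(OC)c1)[C@@H](c1cc(Cl)c(OC)cc1OCOC)C)c1ccc(cc1)[N+](=O)[O-]
F4 | step 9 | (1S,2R)-2-[5-chloro-4-methoxy-2-(methoxymethoxy)phenyl]-1-(3,4,5-trimethoxyphenyl)propan-1-ol | O[C@H](c1cc(OC)c(OC)c(OC)c1)[C@@H](c1cc(Cl)c(OC)cc1OCOC)C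
F5 | step 9 | 4-chloro-2-[(1S,2R)-1-hydroxy-1-(3,4,5-trimethoxyphenyl)propan-2-yl]-5-methoxyphenol | O[C@H](c1cc(OC)c(OC)c(OC)c1)[C@@H](c1cc(Cl)c(OC)cc1O)C
F6 | step 10 | (2R,3R)-6-methoxy-3-methyl-5-(4,4,5,5-tetramethyl-1,3,2-dioxaborolan-2-yl)-2-(3,4,5-trimethoxyphenyl)-2,3-dihydro-1-benzofuran | CC1(C)OB(OC1(C)C)c1cc2c(cc1OC)O[C@@H](c1cc(OC)c(OC)c(OC)c1)[C@@H]2C
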